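Ring B (the cyclohexene) is closed last, onto a complete ring A. In eudesmane numbering its C1(O)–C2(O)–C3=C4(CH3) unit is an α'-oxy enone in disguise, held between the quaternary carbon C10 and the ring-fusion carbon C5. The key step clips the two-carbon unit C2–C3 between a C10 aldehyde (C1) and a C5 isopropenyl group (C4) in one flask: chelation-controlled addition of lithiated methoxyallene forms C1–C2, acid unveils the vinyl ketone, ring-closing metathesis forms C3=C4. Its precursor is a monocyclic keto aldehyde. C1 remains epimerisable, so its epimers converge; substrate-controlled hydride delivery then sets C2 and C9.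

Key step: step 6

Remark on numbering: eudesmane numbering is used for all intermediates; ring A = C5–C6–C7–C8–C9–C10, ring B = C1–C2–C3–C4–C5–C10; C14 is the CH2O carbon on C10, C15 the methyl on C4, C11–C13 the isopropenyl group on C7; α is the face of C14, β the opposite face (that of H5).
Assumption: (S)-BINAP delivers the alkenyl group to the enantioface that gives the (S)-configured β-carbon, as it does with cyclohex-2-en-1-one.

Step 1
Reactants: 1 cyclohex-2-en-1-one
Product: 3 rac-6-({[tri(propan-2-yl)silyl]oxy}methyl)cyclohex-2-en-1-one, via lithium dienolate 2 (not isolated)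
Conditions: LiN(iPr)2, THF, −78 °C; then (iPr)3SiOCH2Cl, DMPU, −78 → −20 °C
Reagents that add atoms: (triisopropylsiloxy)methyl chloride, ClCO[Si](C(C)C)(C(C)C)C(C)C
Why: Kinetic deprotonation at C6 gives the cross-conjugated lithium dienolate, whose C-alkylation (enolate alkylation) by the reactive α-chloro ether installs the protected C14 carbinol carbon; the new centre is racemic and is erased in step 3.

Step 2
Reactants: 3 rac-6-({[tri(propan-2-yl)silyl]oxy}methyl)cyclohex-2-en-1-one
Product: 4 (5S)-5-(prop-1-en-2-yl)-2-({[tri(propan-2-yl)silyl]oxy}methyl)cyclohexan-1-one (both C2 epimers)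
Conditions: [Rh(cod)Cl]2 (2.5 mol%), (S)-BINAP (6 mol%), KOH (10 mol%), 1,4-dioxane/H2O (10:1), 40 °C
Reagents that add atoms: 4,4,5,5-tetramethyl-2-(prop-1-en-2-yl)-1,3,2-dioxaborolane, C=C(C)B1OC(C)(C)C(C)(C)O1
Why: Hayashi–Miyaura rhodium-catalysed asymmetric conjugate addition, in which the (S)-BINAP–rhodium alkenyl species should add to one enantioface of the enone under catalyst control, so that both enantiomers of racemic 3 give the (5S) centre (C7 of the target) while the configuration at C2 is irrelevant.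

Step 3
Reactants: 4 (5S)-5-(prop-1-en-2-yl)-2-({[tri(propan-2-yl)silyl]oxy}methyl)cyclohexan-1-one
Product: 6 (5S)-5-(prop-1-en-2-yl)-2-({[tri(propan-2-yl)silyl]oxy}methyl)cyclohex-2-en-1-one, via trimethylsilyl enol ether 5 (not isolated)
Conditions: Me3SiCl, NaI, Et3N, MeCN, 23 °C; then Pd(OAc)2 (1.05 equiv), MeCN, 23 °C
Reagents that add atoms: none
Why: Saegusa–Ito oxidation, in which equilibrating silylation should give the more substituted silyl enol ether 5 and palladation followed by β-hydride elimination of a ring hydrogen should give the 2-substituted enone, converging both C2 epimers of 4 into one compound.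

Step 4
Reactants: 6 (5S)-5-(prop-1-en-2-yl)-2-({[tri(propan-2-yl)silyl]oxy}methyl)cyclohex-2-en-1-one
Product: 8 (2S,3R,5S)-2-(hydroxymethyl)-3,5-di(prop-1-en-2-yl)-2-({[tri(propan-2-yl)silyl]oxy}methyl)cyclohexan-1-one, via bromomagnesium enolate 7 (not isolated)
Conditions: CH2=C(CH3)MgBr, CuBr·SMe2 (10 mol%), THF, −40 °C; then CH2O (gas), −40 → 0 °C; aq. NH4Cl
Reagents that add atoms: isopropenylmagnesium bromide, C=C(C)[Mg]Br; formaldehyde, C=O
Why: Copper-catalysed conjugate addition followed by aldol trapping with formaldehyde, in which the organocopper should add axially anti to the C7 isopropenyl group as with 5-substituted cyclohexenones (sets C5) and the enolate should be hydroxymethylated on the face anti to the new C5 substituent (sets C10, the new CH2OH being the future C1).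

Step 5
Reactants: 8 (2S,3R,5S)-2-(hydroxymethyl)-3,5-di(prop-1-en-2-yl)-2-({[tri(propan-2-yl)silyl]oxy}methyl)cyclohexan-1-one
Product: 9 (1R,2R,4S)-6-oxo-2,4-di(prop-1-en-2-yl)-1-({[tri(propan-2-yl)silyl]oxy}methyl)cyclohexane-1-carbaldehyde
Conditions: Dess–Martin periodinane, CH2Cl2, 0 → 23 °C
Reagents that add atoms: none
Why: Dess–Martin oxidation of the neopentyl primary alcohol should give the non-enolisable β-keto aldehyde without touching the ketone, the silyl ether or the alkenes, and no stereocentre changes.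

Step 6
Reactants: 9 (1R,2R,4S)-6-oxo-2,4-di(prop-1-en-2-yl)-1-({[tri(propan-2-yl)silyl]oxy}methyl)cyclohexane-1-carbaldehyde
Product: 12 (1R,5R,7S,10R)-1-hydroxy-14-{[tri(propan-2-yl)silyl]oxy}eudesma-3,11-diene-2,9-dione, via allenyl carbinol 10 (not isolated), via hydroxy dienone 11 (not isolated)
Conditions: MgBr2·OEt2, CH2Cl2, −78 °C; CH2=C=C(OMe)Li (from methoxyallene, n-BuLi, THF, −40 °C), −78 °C; then 1 M HCl (aq, 1.2 equiv), 0 °C; then second-generation Hoveyda–Grubbs catalyst RuCl2(=CH-C6H4-2-OiPr)(H2IMes) (5 mol%), toluene, 60 °C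
Reagents that add atoms: methoxyallene (1-methoxypropa-1,2-diene), COC=C=C; water, O
Why: Magnesium bromide chelates the C1 aldehyde and C9 ketone oxygens, lithiated methoxyallene (an acryloyl anion equivalent) adds through its oxygen-bearing carbon to the aldehyde only (C1–C2 bond, 10), aqueous acid hydrolyses the allenyl enol ether to the vinyl ketone 11, and the ruthenium alkylidene then joins the enone vinyl carbon C3 to the isopropenyl carbon C4 with loss of ethene (C3=C4 bond). The closest known reaction types are the alkoxyallene route to α'-hydroxy enones and ring-closing metathesis to β-methyl cyclohexenones, here run in one flask. Ring B closes as a six-membered ring by ring-closing metathesis between two terminal alkenes; the C7 isopropenyl group could only give a bridged eight-membered ring and should stay out. The new stereocentre C1 is set by the chelate, the nucleophile entering past the C14H2O arm and anti to ring carbon C5 (O1 α, equatorial in 12), and because C1 is α to the C2 ketone any epimer should converge on this equatorial isomer by enolisation (brief DBU treatment). The step needs aldehyde-over-ketone selectivity, secured by the higher electrophilicity of the chelated aldehyde over the neopentyl C9 ketone at −78 °C, and a single ring-closure mode, secured by the fixed positions of the two alkenes; C5 carries no carbonyl group and cannot epimerise.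

Step 7
Reactants: 12 (1R,5R,7S,10R)-1-hydroxy-14-{[tri(propan-2-yl)silyl]oxy}eudesma-3,11-diene-2,9-dione
Product: 13 (1R,5R,7S,10R)-2,9-dioxo-14-{[tri(propan-2-yl)silyl]oxy}eudesma-3,11-dien-1-yl 3-methylbut-2-enoate
Conditions: 3-methylbut-2-enoic acid, DCC, DMAP (20 mol%), CH2Cl2, 0 → 23 °C
Reagents that add atoms: 3-methylbut-2-enoic acid, CC(C)=CC(=O)O
Why: Steglich esterification of the α-ketol hydroxyl, in which carbodiimide activation of the acid avoids the vinylketene pathway that deconjugates the acid chloride, and C1 keeps its equatorial configuration.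

Step 8
Reactants: 13 (1R,5R,7S,10R)-2,9-dioxo-14-{[tri(propan-2-yl)silyl]oxy}eudesma-3,11-dien-1-yl 3-methylbut-2-enoate
Product: 14 (1R,2S,5R,7S,9S,10S)-2,9-dihydroxy-14-{[tri(propan-2-yl)silyl]oxy}eudesma-3,11-dien-1-yl 3-methylbut-2-enoate
Conditions: NaBH4, CeCl3·7H2O, MeOH/THF, −40 → 0 °C
Reagents that add atoms: none
Why: Luche reduction of both ketones under steric approach control in the rigid trans-decalin, in which hydride should reach C2 from the β-face, anti to the syn-axial C14H2O group (α-alcohol, cis to O1), and should reach C9 from the α-face because the axial β-approach is blocked by the syn-axial C7 isopropenyl group (β, axial alcohol).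

Step 9
Reactants: 14 (1R,2S,5R,7S,9S,10S)-2,9-dihydroxy-14-{[tri(propan-2-yl)silyl]oxy}eudesma-3,11-dien-1-yl 3-methylbut-2-enoate
Product: 15 (1R,2S,5R,7S,9S,10S)-2,9-diacetoxy-14-{[tri(propan-2-yl)silyl]oxy}eudesma-3,11-dien-1-yl 3-methylbut-2-enoate
Conditions: Ac2O, pyridine, DMAP (cat.), CH2Cl2, 23 °C
Reagents that add atoms: acetic anhydride, CC(=O)OC(C)=O
Why: DMAP-catalysed acetylation (nucleophilic acyl substitution) of both secondary alcohols, which touches no stereocentre.

Step 10
Reactants: 15 (1R,2S,5R,7S,9S,10S)-2,9-diacetoxy-14-{[tri(propan-2-yl)silyl]oxy}eudesma-3,11-dien-1-yl 3-methylbut-2-enoate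
Product: 16 (1R,2S,5R,7S,9S,10S)-2,9-diacetoxy-14-hydroxyeudesma-3,11-dien-1-yl 3-methylbut-2-enoate (CNP0320218.1)
Conditions: HF·pyridine, pyridine/THF, 0 → 23 °C
Reagents that add atoms: none
Why: Fluoride-mediated desilylation under buffered, weakly acidic conditions should free the C14 alcohol without ester cleavage or acyl migration, and no stereocentre is touched.

Compound list
1 | cyclohex-2-en-1-one | O=C1C=CCCC1 | starting material
2 | lithium cyclohexa-1,5-dien-1-olate (cross-conjugated dienolate of 1) | [Li]OC1=CCCC=C1 | intermediate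
3 | rac-6-({[tri(propan-2-yl)silyl]oxy}methyl)cyclohex-2-en-1-one | O=C1C=CCCC1CO[Si](C(C)C)(C(C)C)C(C)C | intermediate
4 | (5S)-5-(prop-1-en-2-yl)-2-({[tri(propan-2-yl)silyl]oxy}methyl)cyclohexan-1-one, both C2 epimers | C=C(C)[C@@H]1CC(=O)C(CO[Si](C(C)C)(C(C)C)C(C)C)CC1 | intermediate
5 | (S)-trimethyl{[5-(prop-1-en-2-yl)-2-({[tri(propan-2-yl)silyl]oxy}methyl)cyclohex-1-en-1-yl]oxy}silane | C=C(C)[C@@H]1CC(O[Si](C)(C)C)=C(CO[Si](C(C)C)(C(C)C)C(C)C)CC1 | intermediate
6 | (5S)-5-(prop-1-en-2-yl)-2-({[tri(propan-2-yl)silyl]oxy}methyl)cyclohex-2-en-1-one | C=C(C)[C@@H]1CC(=O)C(CO[Si](C(C)C)(C(C)C)C(C)C)=CC1 | intermediate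
7 | bromomagnesium enolate from 1,4-addition to 6 (new isopropenyl group at C5 trans to the one at C7) | C=C(C)[C@@H]1CC(O[Mg]Br)=C(CO[Si](C(C)C)(C(C)C)C(C)C)[C@H](C1)C(C)=C | intermediate
8 | (2S,3R,5S)-2-(hydroxymethyl)-3,5-di(prop-1-en-2-yl)-2-({[tri(propan-2-yl)silyl]oxy}methyl)cyclohexan-1-one (CH2OH trans to the C3 isopropenyl group) | C=C(C)[C@@H]1CC(=O)[C@@](CO)(CO[Si](C(C)C)(C(C)C)C(C)C)[C@H](C1)C(C)=C | intermediate
9 | (1R,2R,4S)-6-oxo-2,4-di(prop-1-en-2-yl)-1-({[tri(propan-2-yl)silyl]oxy}methyl)cyclohexane-1-carbaldehyde | C=C(C)[C@@H]1CC(=O)[C@@](C=O)(CO[Si](C(C)C)(C(C)C)C(C)C)[C@H](C1)C(C)=C | intermediate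
10 | allenyl carbinol: 9 with the formyl group turned into a (1R)-1-hydroxy-2-methoxybuta-2,3-dien-1-yl group | C=C(C)[C@@H]1CC(=O)[C@@]([C@@H](O)C(OC)=C=C)(CO[Si](C(C)C)(C(C)C)C(C)C)[C@H](C1)C(C)=C | intermediate
11 | hydroxy dienone: 9 with the formyl group turned into a (1R)-1-hydroxy-2-oxobut-3-en-1-yl group | C=C(C)[C@@H]1CC(=O)[C@@]([C@@H](O)C(=O)C=C)(CO[Si](C(C)C)(C(C)C)C(C)C)[C@H](C1)C(C)=C | intermediate
12 | (1R,5R,7S,10R)-1-hydroxy-14-{[tri(propan-2-yl)silyl]oxy}eudesma-3,11-diene-2,9-dione (trans-fused, 1α-OH equatorial) | C=C(C)[C@@H]1CC(=O)[C@@]2(CO[Si](C(C)C)(C(C)C)C(C)C)[C@H](C1)C(C)=CC(=O)[C@@H]2O | intermediate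
13 | (1R,5R,7S,10R)-2,9-dioxo-14-{[tri(propan-2-yl)silyl]oxy}eudesma-3,11-dien-1-yl 3-methylbut-2-enoate | C=C(C)[C@@H]1CC(=O)[C@@]2(CO[Si](C(C)C)(C(C)C)C(C)C)[C@H](C1)C(C)=CC(=O)[C@@H]2OC(=O)C=C(C)C | intermediate
14 | (1R,2S,5R,7S,9S,10S)-2,9-dihydroxy-14-{[tri(propan-2-yl)silyl]oxy}eudesma-3,11-dien-1-yl 3-methylbut-2-enoate (2α-OH, 9β-OH) | C=C(C)[C@@H]1C[C@H](O)[C@@]2(CO[Si](C(C)C)(C(C)C)C(C)C)[C@H](C1)C(C)=C[C@H](O)[C@@H]2OC(=O)C=C(C)C | intermediate
15 | (1R,2S,5R,7S,9S,10S)-2,9-diacetoxy-14-{[tri(propan-2-yl)silyl]oxy}eudesma-3,11-dien-1-yl 3-methylbut-2-enoate | C=C(C)[C@@H]1C[C@H](OC(C)=O)[C@@]2(CO[Si](C(C)C)(C(C)C)C(C)C)[C@H](C1)C(C)=C[C@H](OC(C)=O)[C@@H]2OC(=O)C=C(C)C | intermediate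
16 | (1R,2S,5R,7S,9S,10S)-2,9-diacetoxy-14-hydroxyeudesma-3,11-dien-1-yl 3-methylbut-2-enoate (CNP0320218.1) | C=C(C)[C@@H]1C[C@H](OC(C)=O)[C@@]2(CO)[C@H](C1)C(C)=C[C@H](OC(C)=O)[C@@H]2OC(=O)C=C(C)C | target

Total step count: 10. Longest linear sequence: 10 steps, from cyclohex-2-en-1-one.

Steps most likely to fail

Step 6. The acid-labile allenyl ether or the free vinyl ketone may be lost (cyclisation, oligomerisation) before metathesis, and the metathesis between two deactivated alkenes may stall. The fallback sets out from 9 and comes back at 12; it brings the acyl anion in as a dithiane and closes the ring on an electron-neutral diene in a separate operation. 2-Lithio-2-vinyl-1,3-dithiane (n-BuLi, THF, −78 °C) should add through its dithiane carbon to the MgBr2-chelated aldehyde 9 to give the vinyl dithiane carbinol F1. Ring-closing metathesis of F1 (second-generation Grubbs catalyst RuCl2(=CHPh)(H2IMes)(PCy3), CH2Cl2, 40 °C) should give the ring-B dithiane F2. Alkylative dithiane hydrolysis (MeI, CaCO3, aqueous MeCN) should then give 12.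

Step 8. Hydride may approach C9 from the β-face and give the equatorial alcohol, and the senecioyl group may migrate from O1 to the new cis O2 alkoxide. The fallback sets out from 13 and comes back at 16; it sets C9 by intramolecular hydride delivery from the C14 hydroxyl. HF·pyridine should free the primary alcohol to give the hydroxy diketone F3. Evans–Saksena reduction (Me4NBH(OAc)3, MeCN/AcOH, −20 °C) should deliver hydride to the β-hydroxy ketone carbon C9 from the α-face and leave the enone untouched, giving the 9β,14-diol F4. Luche reduction at −78 °C should then reduce C2 to the triol F5. Peracetylation (Ac2O, DMAP) should give the triacetate F6, and lipase-mediated hydrolysis of the primary acetate (Candida antarctica lipase B, phosphate buffer/MTBE) should give 16.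

Step 3. β-Hydride elimination may run toward the oxygen-bearing exocyclic carbon, or silyloxide may be lost from the β-silyloxy ketone. The fallback sets out from 4 and comes back at 6; it replaces palladium by a selenoxide syn-elimination, which avoids oxygen-bearing carbons. The silyl enol ether 5 should be selenenylated at the tetrasubstituted carbon (PhSeCl, CH2Cl2, −78 °C) to give the α-phenylselanyl ketone F7. Oxidation (H2O2, pyridine, CH2Cl2, 0 °C) should then give 6.

Further compounds
F1 | step 6 | vinyl dithiane carbinol: 9 with the formyl group turned into a (R)-hydroxy(2-vinyl-1,3-dithian-2-yl)methyl group | C=C(C)[C@@H]1CC(=O)[C@@]([C@@H](O)C2(C=C)SCCCS2)(CO[Si](C(C)C)(C(C)C)C(C)C)[C@H](C1)C(C)=C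
F2 | step 6 | ring-B dithiane: the C2 propane-1,3-diyl dithioketal of 12 | C=C(C)[C@@H]1CC(=O)[C@@]2(CO[Si](C(C)C)(C(C)C)C(C)C)[C@H](C1)C(C)=CC3(SCCCS3)[C@@H]2O
F3 | step 8 | (1R,5R,7S,10R)-14-hydroxy-2,9-dioxoeudesma-3,11-dien-1-yl 3-methylbut-2-enoate | C=C(C)[C@@H]1CC(=O)[C@@]2(CO)[C@H](C1)C(C)=CC(=O)[C@@H]2OC(=O)C=C(C)C
F4 | step 8 | (1R,5R,7S,9S,10S)-9,14-dihydroxy-2-oxoeudesma-3,11-dien-1-yl 3-methylbut-2-enoate | C=C(C)[C@@H]1C[C@H](O)[C@@]2(CO)[C@H](C1)C(C)=CC(=O)[C@@H]2OC(=O)C=C(C)C
F5 | step 8 | (1R,2S,5R,7S,9S,10S)-2,9,14-trihydroxyeudesma-3,11-dien-1-yl 3-methylbut-2-enoate | C=C(C)[C@@H]1C[C@H](O)[C@@]2(CO)[C@H](C1)C(C)=C[C@H](O)[C@@H]2OC(=O)C=C(C)C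
F6 | step 8 | (1R,2S,5R,7S,9S,10S)-2,9,14-triacetoxyeudesma-3,11-dien-1-yl 3-methylbut-2-enoate | C=C(C)[C@@H]1C[C@H](OC(C)=O)[C@@]2(COC(C)=O)[C@H](C1)C(C)=C[C@H](OC(C)=O)[C@@H]2OC(=O)C=C(C)C
F7 | step 3 | (5S)-2-(phenylselanyl)-5-(prop-1-en-2-yl)-2-({[tri(propan-2-yl)silyl]oxy}methyl)cyclohexan-1-one, both C2 epimers | C=C(C)[C@@H]1CC(=O)C(CO[Si](C(C)C)(C(C)C)C(C)C)([Se]c2ccccc2)CC1
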